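**The problem**

Target 17 is a 6,8-dihydroxy-3,4-dihydroisocoumarin. Resorcinol ring A is fused to δ-lactone ring B (C1 carbonyl, O2, C3, C4, C4a, C8a), and C3 carries an unbranched eleven-carbon chain (C1' to C11') with a secondary alcohol at C6'. The only stereocentres are C3 (R) and C6' (S). Five methylene groups lie between them, so neither can direct the other, and each has to come from reagent control or from the chiral pool. The chain between them has no functional group, so a bond made there must leave nothing behind, or only an alkene that hydrogenation can erase. The two phenols are acidic and oxidisable and have to be masked through the organometallic steps, with a group that leaves under neutral conditions because the finished molecule holds a lactone and a free carbinol. Ring B is the resting state of any 2-(2-hydroxyalkyl)benzoate, so a different ester at C1 can only exist while the C3 oxygen is blocked. The feature that opens the route is that C1 can be esterified by the C6' hydroxyl instead of the C3 hydroxyl. That places C1, the ester oxygen, C6', C5', C4', C3', C2', C1', C3, C4, C4a and C8a in a 12-membered benzolactone, in which the C3 oxygen is still five atoms from C1 and can later take the acyl group back to form ring B.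

**Retrosynthesis**

17 from 16. No skeletal bond is cut. Two O-benzyl groups and a C2'=C3' double bond are added back. A closing hydrogenation is neutral, removes both aryl ethers and erases the alkene and its geometry in one operation. Methyl ethers would instead need a Lewis acid in the presence of the lactone and the free alcohol.

16 from 14 (through 15). The C1–O2 bond of ring B is cut, C1 is reattached to the C6' oxygen and the C3 oxygen is silylated. This turns the open C3-to-C6' chain into part of a ring. The neighbouring option keeps ring B and joins the chain by cross-metathesis of the 3-allyl lactone F6 with a terminal alkene; both partners are unhindered monosubstituted alkenes, so a statistical mixture of homo- and heterodimers would result. The forward step needs the freed C3 alkoxide to add to C1 in a six-membered closure and expel the C6' oxygen. It is placed before debenzylation so that no phenoxide deactivates the ester.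

14 from 13. The C2'=C3' double bond is cut by retro ring-closing metathesis. This position keeps the alkene homoallylic to the C3 oxygen and three bonds from C6', so neither carbinol is allylic. It also lets both alkene-bearing halves derive from the same allyl nucleophile 5. The 12-membered ring is opened to an acyclic diene ester whose two stereocentres are already in place. The forward reaction must favour ring closure over oligomerisation.

13 from 10 and 12. The O–C6' bond of the ester is cut, not the acyl C1–O bond. Acid 10 has two ortho substituents and resists attack at its carbonyl, whereas a Mitsunobu reaction forms the bond at the alcohol carbon and is indifferent to that hindrance. The price is inversion, so the alcohol must be the R enantiomer 12.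

12 from 11 and 5. The C4'–C5' bond is cut. Opening the terminal carbon of the commercial epoxide 11 with 5 gives the homoallylic chain in one step and leaves the purchased stereocentre untouched.

10 from 8 (through 9). The C1–C8a bond is cut, with a bromine standing in for the carboxyl group. Starting from a benzoate and building the side chain by lateral metalation was rejected, because the C3 alkoxide formed would close ring B at once. Bromine–lithium exchange and carboxylation put the acid exactly at the halogenated carbon, after the C3 oxygen has been silylated.

8 from 7, and 7 from 4 and 5. The C3–C1' bond is cut. Asymmetric allylboration of the arylacetaldehyde 4 sets C3 by reagent control and delivers the first terminal alkene; silylation then blocks the C3 oxygen.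

4 from 3, 3 from 2, 2 from 1. These are functional-group changes on a commercial arene. The aldehyde comes from the ester, the bromine is placed by electrophilic substitution directed by the two ethers, and the ethers come from benzylation of 1.

**Roads not taken**

Alternative 1: The cut is the C4a–C8a bond of ring A. In the forward direction, mild base (Et3N or Cs2CO3) folds the linear diketo-dioxinone A2: the dioxinone carbon that becomes C8a adds to the ketone that becomes C4a, and loss of water gives the acetonide-masked resorcylate A1. Desilylation would then let the C3 hydroxyl open the dioxinone to ring B. The merits are real. The arene is born with every substituent in place, so no regiochemical question arises as in step 2. The carboxyl and the C8 phenol are protected together, and no dilute macrocyclisation is needed. The weak points are in the precursor. A2 must already contain the whole C3-to-C11' chain with both stereocentres, so the problem of joining the two halves is moved, not solved. The C3 silyloxy group is β to the ketone that the base must enolise, which invites E1cB loss of silanolate. The polycarbonyl chain has to be built by acylations with strong base. The chosen plan needs more protecting-group steps on the arene. Against that it offers a purchased ring A, two small chiral fragments joined by a temporary ester, and no β-alkoxy ketone at any stage.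

Alternative 2: The cuts are C3–C1' and C4–C4a, made together. The alkyllithium from iodide A5 and t-BuLi adds to the vinyl boronate A6, and Pd(OAc)2 with a chiral Mandyphos ligand couples the ate complex with aryl triflate A4. The alkyl group migrates from boron to carbon as the aryl group is delivered, giving the boronate A3 with C3 set by the catalyst. Oxidation with retention, closure of ring B onto the methyl ester and deprotection would finish the synthesis. This is the most convergent of the four plans: three components are joined and a stereocentre is set in one catalytic step, with no tether and no macrocycle. Its weak points are specific to this target. A4 is an electron-rich triflate ortho to an ester. Halide salts from the lithium–iodine exchange are known inhibitors and must be sequestered. The ester must not meet free alkyllithium. The enantioselectivity for a long alkyl migrating group combined with this hindered electrophile is an extrapolation. A5 also needs its own synthesis from the chiral pool. In step count this road is probably shorter. The chosen plan sets against that two stereocentres made by reaction classes proven on exactly these substrate types, and a key step with a simple fallback.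

Alternative 3: The cut is the C1–O2 bond, read as oxygen insertion into a ketone. A Baeyer–Villiger monooxygenase (flavin, NADPH, O2) at mildly basic pH would oxidise the indanone A8, whose C2 epimerises through the enol, with migration of the alkyl-bearing carbon. This would give the isochromanone A7 in a dynamic kinetic resolution. It is the shortest road, the racemic ketone is easy to make, and C3 would be set with no chiral reagent. The risks are concentrated in one step. In an electron-rich aryl ketone the intrinsic preference is aryl migration, which would put the oxygen on the wrong side of the carbonyl, so the enzyme must override it. It must also accept an eleven-carbon lipophilic chain with a remote hydroxyl and distinguish the C2 epimers. After the key step both aryl methyl ethers have to be cleaved with a strong Lewis acid such as BBr3 in the presence of the lactone and the free carbinol, and the C6 ether is the less willing of the two. The chosen plan is longer. It relies only on general reagents and ends with a neutral hydrogenation.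

Key step: step 9

Assumption: step 9 is expected to give both alkene isomers of 14. The E isomer is drawn for 14, 15 and 16, and either isomer is carried forward because step 11 removes the double bond.
Assumption: locants C1 to C8a and C1' to C11' follow the isochromanone numbering of 17 throughout.

**Route**

Step 1
Reactants: 1 methyl 2-(3,5-dihydroxyphenyl)acetate
Product: 2 methyl 2-[3,5-bis(benzyloxy)phenyl]acetate
Conditions: BnBr, K2CO3, acetone, reflux
Reagents that add atoms: benzyl bromide, BrCc1ccccc1
Why: Williamson ether synthesis; carbonate deprotonates only the phenols, which alkylate at oxygen, while the ester and its α-methylene are left alone. Benzyl is chosen because it survives organolithium, Mitsunobu, metathesis and fluoride conditions and leaves in the hydrogenation that also saturates the alkene.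

Step 2
Reactants: 2 methyl 2-[3,5-bis(benzyloxy)phenyl]acetate
Product: 3 methyl 2-[3,5-bis(benzyloxy)-2-bromophenyl]acetate
Conditions: NBS, MeCN, 0 °C → rt
Reagents that add atoms: N-bromosuccinimide, O=C1CCC(=O)N1Br
Why: Electrophilic aromatic bromination; the carbon para to one ether and ortho to the other is attacked in preference to the position flanked by both ethers, as is usual for 3,5-dialkoxyphenylacetates. The bromine marks the future C8a–C1 bond.

Step 3
Reactants: 3 methyl 2-[3,5-bis(benzyloxy)-2-bromophenyl]acetate
Product: 4 2-[3,5-bis(benzyloxy)-2-bromophenyl]acetaldehyde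
Conditions: i-Bu2AlH, CH2Cl2, −78 °C; MeOH, then aq. potassium sodium tartrate (KNaC4H4O6); used crude at once
Reagents that add atoms: none
Why: Partial reduction of an ester; the aluminium hemiacetal is stable at −78 °C and releases the aldehyde only on work-up, and the aryl bromide and benzyl ethers are inert to the hydride. The aldehyde is taken on without storage because arylacetaldehydes enolise and self-condense.

Step 4
Reactants: 4 2-[3,5-bis(benzyloxy)-2-bromophenyl]acetaldehyde; 5 allylmagnesium bromide
Product: 7 (R)-1-[3,5-bis(benzyloxy)-2-bromophenyl]pent-4-en-2-ol, via borinate ester 6 (not isolated)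
Conditions: (+)-Ipc2BOMe [from (−)-α-pinene], 5, Et2O, −78 °C → rt; then 4, −78 °C; NaOH, H2O2, rt
Reagents that add atoms: none
Why: Brown asymmetric allylboration; the B-allyldiisopinocampheylborane made in the flask adds through a chair six-membered transition state, and the isopinocampheyl groups from (−)-α-pinene direct the allyl group to the Re face of the aldehyde, which sets C3 as R. Oxidative work-up cleaves the borinate 6 and leaves the aryl bromide and ethers untouched.

Step 5
Reactants: 7 (R)-1-[3,5-bis(benzyloxy)-2-bromophenyl]pent-4-en-2-ol
Product: 8 {[(R)-1-[3,5-bis(benzyloxy)-2-bromophenyl]pent-4-en-2-yl]oxy}(tert-butyl)dimethylsilane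
Conditions: TBSCl, imidazole, DMF, rt
Reagents that add atoms: tert-butyldimethylsilyl chloride, C[Si](C)(Cl)C(C)(C)C
Why: Standard silylation of a secondary alcohol. The silyl ether keeps the C3 oxygen from closing ring B once the carboxyl is in place, survives lithiation, Mitsunobu and metathesis, and is the group that fluoride later removes to start the ring contraction.

Step 6
Reactants: 8 {[(R)-1-[3,5-bis(benzyloxy)-2-bromophenyl]pent-4-en-2-yl]oxy}(tert-butyl)dimethylsilane
Product: 10 2,4-bis(benzyloxy)-6-[(R)-2-(tert-butyldimethylsilyloxy)pent-4-en-1-yl]benzoic acid, via aryllithium 9 (not isolated)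
Conditions: n-BuLi, THF, −78 °C; CO2, −78 → 0 °C; cold dilute HCl
Reagents that add atoms: carbon dioxide, O=C=O
Why: Bromine–lithium exchange followed by carboxylation; exchange at −78 °C is faster than any deprotonation, and the aryllithium 9 is trapped by CO2 exactly at the carbon that becomes C8a. The terminal alkene, the benzyl ethers and the bulky silyl ether are expected to tolerate the short-lived aryllithium at this temperature.

Step 7
Reactants: 11 (R)-2-pentyloxirane; 5 allylmagnesium bromide
Product: 12 (R)-dec-1-en-5-ol
Conditions: CuI (10 mol%), THF, −40 → 0 °C; aq. NH4Cl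
Reagents that add atoms: none
Why: Copper-catalysed Grignard opening of a terminal epoxide; attack occurs at the unsubstituted carbon by SN2 displacement, so the stereocentre is not involved and the R configuration of 11 is kept.

Step 8
Reactants: 10 2,4-bis(benzyloxy)-6-[(R)-2-(tert-butyldimethylsilyloxy)pent-4-en-1-yl]benzoic acid; 12 (R)-dec-1-en-5-ol
Product: 13 (S)-dec-1-en-5-yl 2,4-bis(benzyloxy)-6-[(R)-2-(tert-butyldimethylsilyloxy)pent-4-en-1-yl]benzoate
Conditions: PPh3, DIAD, toluene, 0 °C → rt
Reagents that add atoms: none
Why: Mitsunobu esterification; the carboxylate displaces the alkoxyphosphonium group at C6' by SN2, so the R alcohol gives the S ester with clean inversion. The new bond forms at the alcohol carbon and not at the carbonyl, so the two ortho substituents of the acid do not slow it.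

Step 9
Reactants: 13 (S)-dec-1-en-5-yl 2,4-bis(benzyloxy)-6-[(R)-2-(tert-butyldimethylsilyloxy)pent-4-en-1-yl]benzoate
Product: 14 (3S,6E,9R)-12,14-bis(benzyloxy)-9-(tert-butyldimethylsilyloxy)-3-pentyl-3,4,5,8,9,10-hexahydro-1H-2-benzoxacyclododecin-1-one (E isomer drawn; Z isomer expected alongside)
Conditions: second-generation Grubbs catalyst RuCl2(=CHPh)(PCy3)(H2IMes) (5 mol%), CH2Cl2 (2 mM), reflux
Reagents that add atoms: none
Why: Ring-closing alkene metathesis: the ruthenium benzylidene exchanges with one terminal alkene of 13 to give a ruthenium alkylidene, which adds to the second alkene by [2+2] cycloaddition to a ruthenacyclobutane, and cycloreversion releases ethylene and the C2'=C3' alkene. The closest known reaction type is ring-closing metathesis of benzoate-tethered dienes to 12- and 14-membered resorcylic macrolides. The one ring formed is the 12-membered lactone (C1, ester O, C6', C5', C4', C3', C2', C1', C3, C4, C4a, C8a), closed end to end between the two chain termini so that both alkene carbons lie inside the ring. No stereocentre is created; C3 and C6' lie two and three bonds from the reacting carbons and are not touched, and the alkene geometry is of no consequence because step 11 removes it. The selectivity needed is ring closure over acyclic oligomerisation, which is secured by millimolar dilution, by loss of volatile ethylene and by the ortho-disubstituted benzoate, whose twisted ester turns both chains to the same side of the arene. Both alkenes are unhindered and monosubstituted and their nearest oxygen substituents are homoallylic or further, so initiation at either end is productive and no stable chelate should hold the catalyst.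

Step 10
Reactants: 14 (3S,6E,9R)-12,14-bis(benzyloxy)-9-(tert-butyldimethylsilyloxy)-3-pentyl-3,4,5,8,9,10-hexahydro-1H-2-benzoxacyclododecin-1-one
Product: 16 (R)-6,8-bis(benzyloxy)-3-[(S,E)-6-hydroxyundec-2-en-1-yl]isochroman-1-one, via hydroxy macrolide alkoxide 15 (not isolated)
Conditions: Bu4NF, THF, 0 °C → rt; aq. NH4Cl
Reagents that add atoms: none
Why: Fluoride desilylation followed by intramolecular transesterification (translactonisation); the C3 alkoxide of 15 adds to C1 in a 6-exo-trig closure and the tetrahedral intermediate expels the C6' alkoxide, driven by the conjugated six-membered benzolactone and release of macrocycle strain. The step is run while the phenols are still benzylated, so no phenoxide lowers the electrophilicity of the ester; no C–O bond at C3 or C6' is broken, so both configurations are kept.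

Step 11
Reactants: 16 (R)-6,8-bis(benzyloxy)-3-[(S,E)-6-hydroxyundec-2-en-1-yl]isochroman-1-one
Product: 17 (R)-6,8-dihydroxy-3-[(S)-6-hydroxyundecyl]isochroman-1-one
Conditions: H2 (1 atm), 10% Pd/C, EtOAc/EtOH, rt
Reagents that add atoms: none
Why: Catalytic hydrogenation saturates the disubstituted alkene of either geometry and hydrogenolyses both aryl benzyl ethers. The lactone, the non-benzylic C3–O bond and the C6' carbinol are not affected.

**Compound list**

1 | methyl 2-(3,5-dihydroxyphenyl)acetate | COC(=O)Cc1cc(O)cc(O)c1 | starting material
2 | methyl 2-[3,5-bis(benzyloxy)phenyl]acetate | COC(=O)Cc1cc(OCc2ccccc2)cc(OCc2ccccc2)c1 | intermediate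
3 | methyl 2-[3,5-bis(benzyloxy)-2-bromophenyl]acetate | COC(=O)Cc1cc(OCc2ccccc2)cc(OCc2ccccc2)c1Br | intermediate
4 | 2-[3,5-bis(benzyloxy)-2-bromophenyl]acetaldehyde | O=CCc1cc(OCc2ccccc2)cc(OCc2ccccc2)c1Br | intermediate
5 | allylmagnesium bromide | C=CC[Mg]Br | starting material
6 | {[(R)-1-[3,5-bis(benzyloxy)-2-bromophenyl]pent-4-en-2-yl]oxy}diisopinocampheylborane (borinate ester, isopinocampheyl groups from (−)-α-pinene) | C=CC[C@@H](OB([C@H]1C[C@H]2C[C@@H]([C@@H]1C)C2(C)C)[C@H]1C[C@H]2C[C@@H]([C@@H]1C)C2(C)C)Cc1cc(OCc2ccccc2)cc(OCc2ccccc2)c1Br | intermediate
7 | (R)-1-[3,5-bis(benzyloxy)-2-bromophenyl]pent-4-en-2-ol | C=CC[C@@H](O)Cc1cc(OCc2ccccc2)cc(OCc2ccccc2)c1Br | intermediate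
8 | {[(R)-1-[3,5-bis(benzyloxy)-2-bromophenyl]pent-4-en-2-yl]oxy}(tert-butyl)dimethylsilane | C=CC[C@@H](O[Si](C)(C)C(C)(C)C)Cc1cc(OCc2ccccc2)cc(OCc2ccccc2)c1Br | intermediate
9 | {2,4-bis(benzyloxy)-6-[(R)-2-(tert-butyldimethylsilyloxy)pent-4-en-1-yl]phenyl}lithium | C=CC[C@@H](O[Si](C)(C)C(C)(C)C)Cc1cc(OCc2ccccc2)cc(OCc2ccccc2)c1[Li] | intermediate
10 | 2,4-bis(benzyloxy)-6-[(R)-2-(tert-butyldimethylsilyloxy)pent-4-en-1-yl]benzoic acid | C=CC[C@@H](O[Si](C)(C)C(C)(C)C)Cc1cc(OCc2ccccc2)cc(OCc2ccccc2)c1C(=O)O | intermediate
11 | (R)-2-pentyloxirane | CCCCC[C@@H]1CO1 | starting material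
12 | (R)-dec-1-en-5-ol | CCCCC[C@@H](O)CCC=C | intermediate
13 | (S)-dec-1-en-5-yl 2,4-bis(benzyloxy)-6-[(R)-2-(tert-butyldimethylsilyloxy)pent-4-en-1-yl]benzoate | C=CC[C@@H](O[Si](C)(C)C(C)(C)C)Cc1cc(OCc2ccccc2)cc(OCc2ccccc2)c1C(=O)O[C@H](CCC=C)CCCCC | intermediate
14 | (3S,6E,9R)-12,14-bis(benzyloxy)-9-(tert-butyldimethylsilyloxy)-3-pentyl-3,4,5,8,9,10-hexahydro-1H-2-benzoxacyclododecin-1-one (E isomer drawn) | O=C1O[C@@H](CCCCC)CC/C=C/C[C@@H](O[Si](C)(C)C(C)(C)C)Cc2cc(OCc3ccccc3)cc(OCc3ccccc3)c12 | intermediate
15 | (3S,6E,9R)-12,14-bis(benzyloxy)-9-hydroxy-3-pentyl-3,4,5,8,9,10-hexahydro-1H-2-benzoxacyclododecin-1-one (present in the flask as its tetrabutylammonium alkoxide) | O=C1O[C@@H](CCCCC)CC/C=C/C[C@@H](O)Cc2cc(OCc3ccccc3)cc(OCc3ccccc3)c12 | intermediate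
16 | (R)-6,8-bis(benzyloxy)-3-[(S,E)-6-hydroxyundec-2-en-1-yl]isochroman-1-one (E isomer drawn) | CCCCC[C@H](O)CC/C=C/C[C@@H]1Cc2cc(OCc3ccccc3)cc(OCc3ccccc3)c2C(=O)O1 | intermediate
17 | (R)-6,8-dihydroxy-3-[(S)-6-hydroxyundecyl]isochroman-1-one | CCCCC[C@H](O)CCCCC[C@@H]1Cc2cc(O)cc(O)c2C(=O)O1 | target

**Step count and least certain steps**

Total step count: 11. Longest linear sequence: 10 steps (steps 1 to 6 and 8 to 11); step 7 is a one-step side branch.

Step 9 (key step). The likely failures are chain growth by intermolecular metathesis outcompeting closure of the 12-membered ring, and migration of a double bond along the chain before closure, which would give a ring-contracted lactone. The fallback reverses the order of the two unions. It sets out from 10 and 12 and returns at 14. Cross-metathesis of 10 with an excess of 12 (second-generation Grubbs catalyst, CH2Cl2, reflux) should give the seco acid 2,4-bis(benzyloxy)-6-[(2R,4E,8R)-2-(tert-butyldimethylsilyloxy)-8-hydroxytridec-4-en-1-yl]benzoic acid F1. It should be separable from the homodimers because it alone carries both an acid and an alcohol. Mitsunobu macrolactonisation of F1 (PPh3, DIAD, toluene, high dilution) then closes the same ring at the O–C6' bond with inversion and gives 14.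

Step 10. Acyl transfer may stall across the unsaturated ring for one alkene isomer, so that silyl cleavage occurs without ring contraction. The fallback sets out from 14 and returns at 17, bypassing 16. Hydrogenation first (H2, Pd/C, EtOAc) should give the saturated, more flexible diphenol (3S,9R)-9-(tert-butyldimethylsilyloxy)-12,14-dihydroxy-3-pentyl-3,4,5,6,7,8,9,10-octahydro-1H-2-benzoxacyclododecin-1-one F2. HF·pyridine in THF would then free the C3 hydroxyl to give (3S,9R)-9,12,14-trihydroxy-3-pentyl-3,4,5,6,7,8,9,10-octahydro-1H-2-benzoxacyclododecin-1-one F3. Catalytic camphorsulfonic acid in toluene should contract F3 to 17 under conditions in which the phenols stay protonated.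

Step 4 (with step 3). The aldehyde may enolise and self-condense before it is allylated, and incomplete facial selectivity would carry a C3 epimer forward as a diastereomer after step 8. The fallback sets out from 3 and returns at 7. Full reduction with LiBH4 gives the stable alcohol 2-[3,5-bis(benzyloxy)-2-bromophenyl]ethan-1-ol F4. Iridium-catalysed transfer-hydrogenative allylation of F4 with allyl acetate ([Ir(cod)Cl]2, the BINAP enantiomer that delivers allyl to the Re face, Cs2CO3, 4-chloro-3-nitrobenzoic acid, THF, 100 °C) forms the aldehyde only transiently at the metal and should give 7 under catalyst control.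

Step 8. Displacement at the secondary carbon by a weakly acidic, electron-rich carboxylic acid may be slow, which allows elimination at C6' or acyl transfer to the reduced azodicarboxylate. The fallback sets out from 12 and 10 and returns at 13. The alcohol is converted with MsCl and Et3N into (R)-dec-1-en-5-yl methanesulfonate F5, and the caesium salt of 10 (Cs2CO3, DMF, 50 °C) displaces the sulfonate of F5 with inversion.

Step 6. Silicon may migrate from oxygen to the lithiated carbon, or the aryllithium may be protonated before it meets CO2. The fallback sets out from 7 and returns at 10. Treating 7 with two equivalents of n-BuLi forms the alkoxide and then the aryllithium, which cannot suffer silyl migration; CO2 and acidification give the lactone (R)-3-allyl-6,8-bis(benzyloxy)isochroman-1-one F6. KOH in aqueous THF opens F6 to potassium 2,4-bis(benzyloxy)-6-[(R)-2-hydroxypent-4-en-1-yl]benzoate F7. TBSCl and imidazole in DMF silylate both oxygens to give tert-butyldimethylsilyl 2,4-bis(benzyloxy)-6-[(R)-2-(tert-butyldimethylsilyloxy)pent-4-en-1-yl]benzoate F8. K2CO3 in aqueous methanol cleaves only the silyl ester of F8 and gives 10.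

**Further compounds**

F1 | step 9 | 2,4-bis(benzyloxy)-6-[(2R,4E,8R)-2-(tert-butyldimethylsilyloxy)-8-hydroxytridec-4-en-1-yl]benzoic acid | CCCCC[C@@H](O)CC/C=C/C[C@@H](O[Si](C)(C)C(C)(C)C)Cc1cc(OCc2ccccc2)cc(OCc2ccccc2)c1C(=O)O
F2 | step 10 | (3S,9R)-9-(tert-butyldimethylsilyloxy)-12,14-dihydroxy-3-pentyl-3,4,5,6,7,8,9,10-octahydro-1H-2-benzoxacyclododecin-1-one | O=C1O[C@@H](CCCCC)CCCCC[C@@H](O[Si](C)(C)C(C)(C)C)Cc2cc(O)cc(O)c12
F3 | step 10 | (3S,9R)-9,12,14-trihydroxy-3-pentyl-3,4,5,6,7,8,9,10-octahydro-1H-2-benzoxacyclododecin-1-one | O=C1O[C@@H](CCCCC)CCCCC[C@@H](O)Cc2cc(O)cc(O)c12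
F4 | step 4 | 2-[3,5-bis(benzyloxy)-2-bromophenyl]ethan-1-ol | OCCc1cc(OCc2ccccc2)cc(OCc2ccccc2)c1Br
F5 | step 8 | (R)-dec-1-en-5-yl methanesulfonate | CCCCC[C@@H](OS(C)(=O)=O)CCC=C
F6 | step 6 | (R)-3-allyl-6,8-bis(benzyloxy)isochroman-1-one | C=CC[C@@H]1Cc2cc(OCc3ccccc3)cc(OCc3ccccc3)c2C(=O)O1
F7 | step 6 | potassium 2,4-bis(benzyloxy)-6-[(R)-2-hydroxypent-4-en-1-yl]benzoate | C=CC[C@@H](O)Cc1cc(OCc2ccccc2)cc(OCc2ccccc2)c1C(=O)[O-].[K+]
F8 | step 6 | tert-butyldimethylsilyl 2,4-bis(benzyloxy)-6-[(R)-2-(tert-butyldimethylsilyloxy)pent-4-en-1-yl]benzoate | C=CC[C@@H](O[Si](C)(C)C(C)(C)C)Cc1cc(OCc2ccccc2)cc(OCc2ccccc2)c1C(=O)O[Si](C)(C)C(C)(C)C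
A1 | alternative 1 | 7-hydroxy-2,2-dimethyl-5-[(2R,8S)-2,8-bis(tert-butyldimethylsilyloxy)tridecyl]-4H-1,3-benzodioxin-4-one | CC1(C)Oc2cc(O)cc(C[C@H](O[Si](C)(C)C(C)(C)C)CCCCC[C@@H](O[Si](C)(C)C(C)(C)C)CCCCC)c2C(=O)O1
A2 | alternative 1 | 6-[(6R,12S)-6,12-bis(tert-butyldimethylsilyloxy)-2,4-dioxoheptadecyl]-2,2-dimethyl-4H-1,3-dioxin-4-one | CC1(C)OC(CC(=O)CC(=O)C[C@H](O[Si](C)(C)C(C)(C)C)CCCCC[C@@H](O[Si](C)(C)C(C)(C)C)CCCCC)=CC(=O)O1
A3 | alternative 2 | methyl 2,4-bis(benzyloxy)-6-[(2R,8S)-2-(4,4,5,5-tetramethyl-1,3,2-dioxaborolan-2-yl)-8-(tert-butyldimethylsilyloxy)tridecyl]benzoate | COC(=O)c1c(OCc2ccccc2)cc(OCc2ccccc2)cc1C[C@H](B1OC(C)(C)C(C)(C)O1)CCCCC[C@@H](O[Si](C)(C)C(C)(C)C)CCCCC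
A4 | alternative 2 | methyl 2,4-bis(benzyloxy)-6-{[(trifluoromethyl)sulfonyl]oxy}benzoate | COC(=O)c1c(OCc2ccccc2)cc(OCc2ccccc2)cc1OS(=O)(=O)C(F)(F)F
A5 | alternative 2 | (S)-tert-butyl[(1-iodoundecan-6-yl)oxy]dimethylsilane | CCCCC[C@H](O[Si](C)(C)C(C)(C)C)CCCCCI
A6 | alternative 2 | 4,4,5,5-tetramethyl-2-vinyl-1,3,2-dioxaborolane | C=CB1OC(C)(C)C(C)(C)O1
A7 | alternative 3 | (R)-3-[(S)-6-hydroxyundecyl]-6,8-dimethoxyisochroman-1-one | CCCCC[C@H](O)CCCCC[C@@H]1Cc2cc(OC)cc(OC)c2C(=O)O1
A8 | alternative 3 | 2-[(S)-6-hydroxyundecyl]-5,7-dimethoxyindan-1-one (C2 epimers interconverting) | CCCCC[C@H](O)CCCCCC1Cc2cc(OC)cc(OC)c2C1=O
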